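## Retrosynthetic overview
- Ring C is the only ring made, and it is closed last. Disconnecting O1–C2 gives (E)-2',3'-dihydroxy-4',5',6',3,4-pentamethoxychalcone, and an enantioselective 6-endo-trig oxa-Michael closure sets C2 as (S).
- The 2',3'-catechol (future O1 and 8-OH) is the handle by which a boron co-catalyst binds the substrate, so no protecting group is needed.
- The chalcone comes from a Claisen–Schmidt condensation of 2,3-dihydroxy-4,5,6-trimethoxyacetophenone with veratraldehyde.
- The acetophenone comes from C-acylation of 3,4,5-trimethoxycatechol, at its one free ring position, with acetic acid.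
- The catechol comes from ortho C–O oxygenation of 3,4,5-trimethoxyphenol. Rings A and B are bought as arenes.

Assumption: the sense of induction of the new step cannot be fixed on paper. The quinine- and quinidine-derived thioureas are equally commercial, and the pseudo-enantiomer that leads to the (2S) product is assigned by the first analytical run (chiral HPLC, circular dichroism).

## Route

Step 1
Reactants: 1 3,4,5-trimethoxyphenol
Product: 3 3,4,5-trimethoxybenzene-1,2-diol, via 3,4,5-trimethoxy-1,2-benzoquinone 2 (not isolated)
Conditions: IBX (1.1 equiv), DMF, rt, 1–2 h, argon; then aq. Na2S2O4 (3 equiv), EtOAc, rt, 15 min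
Reagents that add atoms: IBX (2-iodoxybenzoic acid), OI1(=O)OC(=O)c2ccccc12
Why: Pentavalent-iodine ortho-oxygenation of an electron-rich phenol, in which the phenol binds to iodine and oxygen is delivered intramolecularly to an ortho carbon (both ortho positions of 1 are equivalent), and dithionite reduces o-quinone 2 to the catechol in the same flask; no stereocentre is formed.

Step 2
Reactants: 3 3,4,5-trimethoxybenzene-1,2-diol, 4 acetic acid
Product: 5 1-(2,3-dihydroxy-4,5,6-trimethoxyphenyl)ethan-1-one
Conditions: AcOH (1.2 equiv), BF3·OEt2 (5 equiv, neat), 80 °C, 2 h, argon; then ice-water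
Reagents that add atoms: none
Why: Nencki-type Friedel–Crafts C-acylation (O-acylation/Fries manifold) at the only unsubstituted ring carbon, which lies ortho to OH and ortho/para to two OMe groups, and boron chelation between the new ketone and the neighbouring OH stops further reaction and spares the 6-OMe.

Step 3
Reactants: 5 1-(2,3-dihydroxy-4,5,6-trimethoxyphenyl)ethan-1-one, 6 3,4-dimethoxybenzaldehyde (veratraldehyde)
Product: 7 (E)-1-(2,3-dihydroxy-4,5,6-trimethoxyphenyl)-3-(3,4-dimethoxyphenyl)prop-2-en-1-one
Conditions: KOH (50% aq., 10 equiv), degassed EtOH, rt, 36 h, argon; then cold dilute aq. HCl to pH 4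
Reagents that add atoms: none
Why: Claisen–Schmidt aldol condensation with a non-enolisable aldehyde, where E1cB dehydration gives the (E)-enone, strong base holds the product as the ring-opened phenolate so no racemic flavanone forms, and excluding oxygen protects the catecholate.

Step 4
Reactants: 7 (E)-1-(2,3-dihydroxy-4,5,6-trimethoxyphenyl)-3-(3,4-dimethoxyphenyl)prop-2-en-1-one
Product: 9 (2S)-2-(3,4-dimethoxyphenyl)-8-hydroxy-5,6,7-trimethoxy-2,3-dihydro-4H-chromen-4-one, via chalcone diphenylborinate ion pair 8 (not isolated)
Conditions: (Ph2B)2O (5 mol%), 1-[3,5-bis(trifluoromethyl)phenyl]-3-(6'-methoxycinchonan-9-yl)thiourea (10 mol%; 9-epi-quinine or 9-epi-quinidine series, of the sense that gives 2S), 4 Å molecular sieves, CH2Cl2, 0 °C, argon, 24–48 h; then aq. citric acid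
Reagents that add atoms: none
Why: Proposed new method: cooperative borinate/chiral-ammonium ion-pair catalysis of a 6-endo-trig oxa-Michael ring closure. The Ph2B unit condenses with the 2',3'-catechol of 7 and the quinuclidine nitrogen takes up the released proton, giving the tight ion pair 8. This removes the 2'-OH···O=C hydrogen bond that locks free 2'-hydroxychalcones in the unreactive rotamer, raises the electron density on O-2' (tetracoordinate boron), and places the thiourea N–H pair on the enone oxygen as an oxyanion hole. O-2' then adds to the Si face of C-β while the B–O-2' bond breaks, which forms O1–C2 and sets (2S), and the ammonium N–H protonates the enolate at C-3. The monodentate borinic ester of the product is displaced by the next chelating catechol, so the product neither inhibits the catalyst nor re-enters the reverse reaction, and the stereocentre is kept under near-neutral conditions. Closest known reaction types: borinic-acid-catalysed activation of 1,2-diols as tetracoordinate borinates for O-acylation, O-alkylation and glycosylation; boronic acid plus chiral amine–thiourea oxa-Michael additions to hydroxy enones; and cinchona-thiourea oxa-Michael cyclisation of activated alkylidene β-keto ester analogues of 2'-hydroxychalcones. None of these has been shown for a borinate-bound phenol adding to a plain chalcone.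

## Compound list
1 | 3,4,5-trimethoxyphenol | COc1cc(O)cc(OC)c1OC | starting material
2 | 3,4,5-trimethoxy-1,2-benzoquinone (3,4,5-trimethoxycyclohexa-3,5-diene-1,2-dione) | COC1=CC(=O)C(=O)C(OC)=C1OC | intermediate (not isolated)
3 | 3,4,5-trimethoxybenzene-1,2-diol | COc1cc(O)c(O)c(OC)c1OC | intermediate
4 | acetic acid | CC(=O)O | starting material
5 | 1-(2,3-dihydroxy-4,5,6-trimethoxyphenyl)ethan-1-one | CC(=O)c1c(O)c(O)c(OC)c(OC)c1OC | intermediate
6 | 3,4-dimethoxybenzaldehyde (veratraldehyde) | COc1ccc(C=O)cc1OC | starting material
7 | (E)-1-(2,3-dihydroxy-4,5,6-trimethoxyphenyl)-3-(3,4-dimethoxyphenyl)prop-2-en-1-one | COc1ccc(/C=C/C(=O)c2c(O)c(O)c(OC)c(OC)c2OC)cc1OC | intermediate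
8 | ion pair of the 2,2-diphenyl-1,3,2-benzodioxaborol-2-uide formed on the 2',3'-catechol of 7 with the quinuclidine-protonated thiourea catalyst (the structure does not show the hand of the catalyst) | COc1ccc(/C=C/C(=O)c2c(OC)c(OC)c(OC)c3O[B-](c4ccccc4)(c4ccccc4)Oc23)cc1OC.COc1ccc2nccc(C(NC(=S)Nc3cc(cc(c3)C(F)(F)F)C(F)(F)F)C3CC4CC[NH+]3CC4C=C)c2c1 | intermediate (not isolated)
9 | (2S)-2-(3,4-dimethoxyphenyl)-8-hydroxy-5,6,7-trimethoxy-2,3-dihydro-4H-chromen-4-one, i.e. (2S)-8-hydroxy-5,6,7,3',4'-pentamethoxyflavanone | COc1ccc([C@@H]2CC(=O)c3c(c(O)c(OC)c(OC)c3OC)O2)cc1OC | target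

## Step count
- Total step count: 4
- Longest linear sequence: 4 (1 → 3 → 5 → 7 → 9)

## Steps most likely to fail

**Step 4 (the proposed new method).**
- Boron may rest as the neutral six-membered 2'-O/C=O chelate instead of the catecholate.
- The borinate oxygen may be too weak a nucleophile.
- The ion pair may give only modest ee.
- Free amine left at the end of the run could slowly racemise 9, so the reaction is quenched with acid as soon as conversion is complete.

Fallback, known chemistry. It sets out from 7. Heating with NaOAc in EtOH at reflux closes the ring without stereocontrol to the racemic flavanone F1. Preparative chiral chromatography (SFC or HPLC, amylose tris(3,5-dimethylphenylcarbamate) phase) separates F1 into 9 and the (2R)-enantiomer F2. F2 is reopened to 7 with KOH in EtOH and cyclised again. The fallback comes back to the route at 9.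

**Step 1 (ortho-oxygenation).**
- The very electron-rich phenol may lose its 4-methoxy group and go to a para-quinone.
- The o-quinone may degrade before it is reduced.
- The air-sensitive, fairly water-soluble catechol may be lost on work-up.

Fallback. It sets out from 1. Magnesium-mediated ortho-formylation (MgCl2, Et3N, (CH2O)n, MeCN, reflux) gives 2-hydroxy-4,5,6-trimethoxybenzaldehyde F3. Dakin oxidation (H2O2, aq. NaOH, 0 °C to rt, then acid) exchanges the formyl group for OH. The fallback comes back to the route at 3.

**Step 3 (condensation on the free catechol).**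
- The catecholate may autoxidise.
- The doubly deprotonated ketone may enolise too slowly.

Fallback. It sets out from 5. NaH and MOMCl in DMF give the bis(methoxymethyl) ether F4. Condensation of F4 with 6 (KOH, EtOH, rt) gives the protected chalcone F5. Mild acid (HCl, MeOH, 40 °C, short time) removes both acetals. The fallback comes back to the route at 7.

## Further compounds
F1 | step 4 | racemic 2-(3,4-dimethoxyphenyl)-8-hydroxy-5,6,7-trimethoxy-2,3-dihydro-4H-chromen-4-one | COc1ccc(C2CC(=O)c3c(c(O)c(OC)c(OC)c3OC)O2)cc1OC
F2 | step 4 | (2R)-2-(3,4-dimethoxyphenyl)-8-hydroxy-5,6,7-trimethoxy-2,3-dihydro-4H-chromen-4-one | COc1ccc([C@H]2CC(=O)c3c(c(O)c(OC)c(OC)c3OC)O2)cc1OC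
F3 | step 1 | 2-hydroxy-4,5,6-trimethoxybenzaldehyde | COc1cc(O)c(C=O)c(OC)c1OC
F4 | step 3 | 1-[4,5,6-trimethoxy-2,3-bis(methoxymethoxy)phenyl]ethan-1-one | CC(=O)c1c(OCOC)c(OCOC)c(OC)c(OC)c1OC
F5 | step 3 | (E)-3-(3,4-dimethoxyphenyl)-1-[4,5,6-trimethoxy-2,3-bis(methoxymethoxy)phenyl]prop-2-en-1-one | COCOc1c(OCOC)c(C(=O)/C=C/c2ccc(OC)c(OC)c2)c(OC)c(OC)c1OC
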